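**Retrosynthetic overview** (A = hydroquinone-type ring, B = para-phenylene, C = catechol-type ring, D = meta-phenylene)
1. All four benzene rings are bought. The only ring formed is the 18-membered macrocycle, closed last at the C–CH2CH2–D bridge by McMurry coupling of an acyclic dialdehyde. One hydrogenation then saturates the alkene and removes the benzyl group.
2. Ring A (4-aryloxy-3-alkylphenol) comes from a 1,2-alkyl shift (dienone–phenol rearrangement) of a 4-alkyl-4-aryloxycyclohexa-2,5-dienone.
3. The dienone comes from oxidative ipso-aryloxylation (dearomatisation) of a para-alkylphenol with 3-hydroxybenzaldehyde, which forms the D–O–A bond.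
4. The para-alkylphenol comes from mono-Ullmann etherification of symmetric 4,4'-dihydroxybibenzyl, which forms the B–O–C bond. The A–CH2CH2–B bridge is bought ready-made.

**Assumption:** the SMILES has no stereodescriptor and the diether macrocycle is conformationally mobile. The target is therefore treated as achiral, and no stereocentre has to be set.

**Step 1**
Reactants: 1 4,4'-(ethane-1,2-diyl)diphenol (3 equiv); 2 4-(benzyloxy)-3-bromobenzaldehyde
Product: 3 4-(benzyloxy)-3-{4-[2-(4-hydroxyphenyl)ethyl]phenoxy}benzaldehyde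
Conditions: CuI (10 mol %), N,N-dimethylglycine (30 mol %), Cs2CO3, dioxane, 90 °C; excess 1 recovered
Reagents that add atoms: none
Why: In this Ullmann–Ma diaryl ether coupling the threefold excess of 1 makes the mono-ether dominate statistically, which breaks the symmetry of the bisphenol, and the non-enolisable aldehyde and the benzyl ether are inert to Cu(I)/carbonate.

**Step 2**
Reactants: 3 4-(benzyloxy)-3-{4-[2-(4-hydroxyphenyl)ethyl]phenoxy}benzaldehyde; 4 3-hydroxybenzaldehyde (10 equiv, inexpensive bulk aromatic)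
Product: 5 4-(benzyloxy)-3-(4-{2-[1-(3-formylphenoxy)-4-oxocyclohexa-2,5-dien-1-yl]ethyl}phenoxy)benzaldehyde
Conditions: PhI(OAc)2 (1.1 equiv, slow addition), 4 Å MS, MeCN, 0 °C; excess 4 removed with cold aq Na2CO3 and recovered
Reagents that add atoms: none
Why: Proposed new method: PhI(OAc)2 oxidises only the electron-rich 4-alkylphenol of 3 to a phenoxenium-type electrophile that is captured at its alkyl-bearing para carbon, as in the known PIDA dearomatisations of 4-alkylphenols with alcohols, water or carboxylic acids (the closest known type, with aryloxy capture at an ipso carbon known intramolecularly in grisan and calixarene spirodienone formation), and 4 is chosen because its CHO is ortho/para to every carbon its OH activates, which raises its oxidation potential, suppresses C–C coupling and leaves oxygen as the nucleophilic site, while C4 of 5 bears two identical enone arms and so is not a stereocentre.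

**Step 3**
Reactants: 5 4-(benzyloxy)-3-(4-{2-[1-(3-formylphenoxy)-4-oxocyclohexa-2,5-dien-1-yl]ethyl}phenoxy)benzaldehyde
Product: 6 4-(benzyloxy)-3-(4-{2-[2-(3-formylphenoxy)-5-hydroxyphenyl]ethyl}phenoxy)benzaldehyde
Conditions: Tf2NH (10 mol %), CH2Cl2 (0.01 M), 0 °C, quenched with NaHCO3 at full conversion
Reagents that add atoms: none
Why: In this dienone–phenol (p-quinol-ether) rearrangement, protonation of the most basic site (the cross-conjugated carbonyl) makes C3 cationic, the phenethyl carbon migrates from C4 to C3 because the cation left at C4 is stabilised by the aryloxy oxygen (the same 1,2-shift as p-quinol → 2-alkylhydroquinone), and loss of H+ gives ring A with OAr, alkyl and free OH correctly placed, while the formyl-deactivated D ring disfavours a competing [3,3] shift.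

**Step 4**
Reactants: 6 4-(benzyloxy)-3-(4-{2-[2-(3-formylphenoxy)-5-hydroxyphenyl]ethyl}phenoxy)benzaldehyde
Product: 7 macrocyclic stilbene (O-benzyl, C–D bridge as CH=CH, E/Z mixture used as such)
Conditions: TiCl4 (12 equiv), Zn (24 equiv), THF, reflux; 6 added over 20 h by syringe pump (final about 2 mM)
Reagents that add atoms: none
Why: Intramolecular McMurry coupling of two aromatic aldehydes under pseudo-high dilution closes the 18-membered ring, free phenols are tolerated as titanium phenoxides when the reagent is in excess, and the alkene geometry does not matter because it is removed in the next step.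

**Step 5**
Reactants: 7 macrocyclic stilbene (E/Z mixture)
Product: 9 target macrocyclic bis(bibenzyl) diether CNP0135015.0, via O-benzyl ether of the saturated macrocycle 8 (not isolated)
Conditions: H2 (1 atm), 10 % Pd/C, EtOAc–EtOH, rt
Reagents that add atoms: none
Why: Catalytic hydrogenation first saturates the stilbene and then hydrogenolyses the benzyl aryl ether, the diaryl ethers and phenols are inert, and no stereocentre is created.

**Compound list**
1 | 4,4'-(ethane-1,2-diyl)diphenol (4,4'-dihydroxybibenzyl) | Oc1ccc(CCc2ccc(O)cc2)cc1 | starting material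
2 | 4-(benzyloxy)-3-bromobenzaldehyde | O=Cc1ccc(OCc2ccccc2)c(Br)c1 | starting material
3 | 4-(benzyloxy)-3-{4-[2-(4-hydroxyphenyl)ethyl]phenoxy}benzaldehyde | O=Cc1ccc(OCc2ccccc2)c(Oc2ccc(CCc3ccc(O)cc3)cc2)c1 | intermediate
4 | 3-hydroxybenzaldehyde | O=Cc1cccc(O)c1 | starting material
5 | 4-(benzyloxy)-3-(4-{2-[1-(3-formylphenoxy)-4-oxocyclohexa-2,5-dien-1-yl]ethyl}phenoxy)benzaldehyde | O=Cc1cccc(OC2(CCc3ccc(Oc4cc(C=O)ccc4OCc4ccccc4)cc3)C=CC(=O)C=C2)c1 | intermediate
6 | 4-(benzyloxy)-3-(4-{2-[2-(3-formylphenoxy)-5-hydroxyphenyl]ethyl}phenoxy)benzaldehyde | O=Cc1cccc(Oc2ccc(O)cc2CCc2ccc(Oc3cc(C=O)ccc3OCc3ccccc3)cc2)c1 | intermediate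
7 | macrocyclic stilbene, ring-C O-benzyl ether (E/Z mixture, geometry left open) | Oc1ccc2c(c1)CCc1ccc(cc1)Oc1cc(ccc1OCc1ccccc1)C=Cc1cccc(c1)O2 | intermediate
8 | ring-C O-benzyl ether of the target (saturated macrocycle, not isolated) | Oc1ccc2c(c1)CCc1ccc(cc1)Oc1cc(ccc1OCc1ccccc1)CCc1cccc(c1)O2 | intermediate
9 | CNP0135015.0 (no stereocentre) | Oc1ccc2c(c1)CCc1ccc(cc1)Oc1cc(ccc1O)CCc1cccc(c1)O2 | target

**Total step count:** 5. **Longest linear sequence:** 5 (1 → 3 → 5 → 6 → 7 → 9).

**Steps most likely to fail**

*Step 2 (intermolecular aryloxy capture).* Acetate or water capture, ortho attack, or oxidation of 4 may win. The fallback sets out from 3 and comes back at 5, and it reverses the polarity of the C–O bond formation.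
- Compound 3 is oxidised with PhI(OAc)2 in MeCN–H2O (standard p-quinol synthesis). This gives the p-quinol 4-(benzyloxy)-3-{4-[2-(1-hydroxy-4-oxocyclohexa-2,5-dien-1-yl)ethyl]phenoxy}benzaldehyde F1.
- The tertiary alkoxide of F1 (NaH, toluene, 0 °C to rt) is O-arylated without metal by (3-formylphenyl)(2,4,6-trimethoxyphenyl)iodonium tosylate F2.
- F2 is prepared in one pot from 3-iodobenzaldehyde, mCPBA, TsOH and 1,3,5-trimethoxybenzene. Ligand coupling transfers the electron-poorer formylphenyl group and gives 5.

*Step 3 (1,2-alkyl shift).* Sigmatropic C–C coupling, loss of the aryloxy group, or fragmentation of the phenethyl group may intervene. The fallback sets out from 3 and comes back at 6, and it moves the rearrangement ahead of the O-arylation.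
- The p-quinol F1 is made from 3 as above. It is rearranged with dilute H2SO4 in dioxane (the classical quinol → alkylhydroquinone shift) to the hydroquinone 4-(benzyloxy)-3-{4-[2-(2,5-dihydroxyphenyl)ethyl]phenoxy}benzaldehyde F3.
- The less hindered OH, meta to the chain, is silylated (TBSCl 1.0 equiv, imidazole, DMF, −20 °C) to the mono-TBS ether F4.
- The remaining hindered OH undergoes Chan–Lam coupling with 3-formylphenylboronic acid (Cu(OAc)2, pyridine, 4 Å MS, air, CH2Cl2) to the silyl-protected diaryl ether F5.
- TBAF then gives 6.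

*Step 4 (McMurry macrocyclisation).* Oligomers or pinacols may form instead. The fallback sets out from 6 and comes back at 7, and it replaces reductive carbonyl coupling by metathesis.
- Double methylenation (MePPh3Br, KOtBu, 4 equiv, THF, 0 °C) gives the divinyl compound 4-(3-ethenylphenoxy)-3-(2-{4-[2-(benzyloxy)-5-ethenylphenoxy]phenyl}ethyl)phenol F6.
- F6 is closed by ring-closing metathesis (Grubbs II, 1 mM, toluene, 80 °C) to 7.

**Further compounds**
F1 | step 2 | 4-(benzyloxy)-3-{4-[2-(1-hydroxy-4-oxocyclohexa-2,5-dien-1-yl)ethyl]phenoxy}benzaldehyde (p-quinol) | O=Cc1ccc(OCc2ccccc2)c(Oc2ccc(CCC3(O)C=CC(=O)C=C3)cc2)c1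
F2 | step 2 | (3-formylphenyl)(2,4,6-trimethoxyphenyl)iodonium tosylate | O=Cc1cccc([I+]c2c(OC)cc(OC)cc2OC)c1.Cc1ccc(cc1)S(=O)(=O)[O-]
F3 | step 3 | 4-(benzyloxy)-3-{4-[2-(2,5-dihydroxyphenyl)ethyl]phenoxy}benzaldehyde | O=Cc1ccc(OCc2ccccc2)c(Oc2ccc(CCc3cc(O)ccc3O)cc2)c1
F4 | step 3 | 4-(benzyloxy)-3-{4-[2-(5-{[tert-butyl(dimethyl)silyl]oxy}-2-hydroxyphenyl)ethyl]phenoxy}benzaldehyde | O=Cc1ccc(OCc2ccccc2)c(Oc2ccc(CCc3cc(O[Si](C)(C)C(C)(C)C)ccc3O)cc2)c1
F5 | step 3 | O-TBS ether of 6 | O=Cc1cccc(Oc2ccc(O[Si](C)(C)C(C)(C)C)cc2CCc2ccc(Oc3cc(C=O)ccc3OCc3ccccc3)cc2)c1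
F6 | step 4 | 4-(3-ethenylphenoxy)-3-(2-{4-[2-(benzyloxy)-5-ethenylphenoxy]phenyl}ethyl)phenol | C=Cc1cccc(Oc2ccc(O)cc2CCc2ccc(Oc3cc(C=C)ccc3OCc3ccccc3)cc2)c1
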